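I began from a one-step world: whatever leaves the solid substrate is captured by the first nucleophile to give the target, or by the second nucleophile to give the other capture product, and the two captures compete.

| flask | solid substrate | first nucleophile | second nucleophile | remark | time |
|---|---|---|---|---|---|
| east | 0.050 M | 0.040 M | 0.055 M | the very flask that is asked about, followed so far |  |
| flask | 0.050 M | 0.0400 M | 0.0550 M |  | 20 h |

east run (percent of the solid substrate charged)

| time / h | target / % | other capture product / % |
|---|---|---|
| 0.333 | 15.6 | 5.2 |
| 0.667 | 36.1 | 14.4 |
| 1.00 | 56.0 | 27.8 |
| 2.00 | 64.9 | 35.3 |
| 4.00 | 63.8 | 35.1 |

(scatter of a reading: 0.5 percentage points)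

- at the start none of the solid substrate is in solution
- a reading or a percentage of target counts all its forms, free or not

* ratio of target to other capture product at 8.0 min
* ratio of target to other capture product at 1.5 h
* ratio of target to other capture product at 20 h

In that world I needed one number. I defined S, the selectivity factor, as the logarithm of the fraction of first nucleophile left over the logarithm of the fraction of second nucleophile left, each fraction reckoned from the products. The reading at 4.00 h gave 4.16. In the one-step world it stood for the ratio of the two capture rate constants. Multiplied by the charge ratio, it put the starting ratio in this flask at 3.02, so I committed to about that at 8.0 min. For the two later times I committed to about the ratio read at 4.00 h, 1.82.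

Was one number enough? The reading at 0.333 h gave 4.48, but it rested on 5.2% of other capture product with a scatter of 0.5 percentage points, so I kept one number.

The forecast gave 3.05, 1.85 and 1.82, on “simple competition with the first nucleophile depleting”. Its factor was 4.25, mine 4.16.

The flask gave 3.66, 1.81 and 1.79.

    starting material → intermediate (k = 0.00150 s⁻¹)
    first nucleophile + intermediate → target (k = 14.0 M⁻¹ s⁻¹)
    second nucleophile + intermediate → other capture product (k = 2.30 M⁻¹ s⁻¹)
    solid substrate ⇌ starting material, rate k4*(cs4 - [starting material]) while solid is left; crystals form when [starting material] > cs4 (solubility = 30.0 mM, k = 6.40 × 10⁻⁴ s⁻¹)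
    crystals ⇌ target, rate k5*(cs5 - [target]) while solid is left; crystals form when [target] > cs5 (solubility = 16.0 mM, k = 0.260 s⁻¹)
    first nucleophile ⇌ dormant form (K = 0.400, k = 7.50 × 10⁻⁴ s⁻¹)

The two later ratios lay near the forecast, but the ratio at 8.0 min, divided by the charge ratio, was 5.03, higher than S. At 0.645 h, the making of target used first nucleophile at 0.78 of the forward rate of its loss to dormant form.

In the neighbour flask with 0.22 M of second nucleophile, 86% of that nucleophile was left at 20 h. With S this gave a ratio of 0.605, and that neighbour flask gave 0.621.

The numbers in the tables were generated by integration with constants of no real substance.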